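Start from the north-west run, which has the charge of the asked flask, and read it by a bench rule: treat the fall of L as one first-order decay and the late fall of E as another, with E peaking between them.

in all of them: L 10 mM

| run | Q | remark | time |
|---|---|---|---|
| north-west | 3 mM | the very flask that is asked about, followed so far |  |
| south | 4.5 mM | run made earlier |  |
| flask | 3.00 mM |  | 15 d |

- north-west (time / d: E / %, L / %): 0.125: 21, 45; 0.250: 27, 27; 0.625: 31, 6; 1.25: 23, 1; 3.00: 7, 0
- south (time / d: E / %, L / %): 0.125: 18, 40; 0.333: 30, 15; 0.833: 27, 4; 2.50: 10, 1; 6.00: 3, 0

(each reading ± 1.5 percentage points)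

- the analysis behind the earlier runs scatters by 1.5 percentage points, standard deviation

- when, up to 15 d, the flask holds most E
- the amount of E, in percent of the L charged, at that time

Take kL, the mean rate of the fall of L in north-west, from its reading at 0.625 d: 4.50 d⁻¹. Take kE from the E readings between 1.25 d and 3.00 d, when L reads 1% or less: 0.680 d⁻¹. Treat the fast fall as finished there and let E run free. L then falls m = 6.62 times faster than E, and this rate ratio sets the rule's peak at ln(m)/(kL − kE) = 0.495 d, with a fraction m^(−m/(m−1)) = 10.8% of L left.

Find the border in south: from 2.50 d to 6.00 d its E falls at 0.344 d⁻¹, half as fast as kE, so the tail is no single decay. Trust the rule only early; the reckoned peak lies earlier than that stretch. Expect a height near the highest north-west reading, 31%.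

The forecast gives 0.5 d (0.35 d to 0.7 d) and 32% (29.5% to 34%), holding that “the maximum up to 15 d is this early one”. The flask gives 31.8% at 0.468 d, with L at 10.3% against the reckoned 10.8%.

    E ⇌ G (K = 8.00, k = 0.0365 h⁻¹)
    L → E (k = 0.108 h⁻¹)
    2 L → X (k = 9.45 L mol⁻¹ h⁻¹)
    L + Q → J (k = 14.1 L mol⁻¹ h⁻¹)

Use m again: the rule puts the peak of E at a fraction s = m^(−1/(m−1)) = 0.714 of the share of L that turns to E, so the flask's peak reckons to a share 44.4%, the rule's selectivity, lower than the 49.4% that E and G together hold in the flask at 15.0 d. South, with m = 9.56 from its own readings, has s = 0.768, and by the same rule its peak of 30.1% reckons to a lower share, 39.2%. In the flask at 0.154 d, the step from L to E has a half-life of 0.27 d against 0.79 d for the forward step from E to G. At that time the flask makes E 5.00 times faster than it uses E up, each step taken net.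

(The earlier runs and the new flask stem from a simulated flask with made-up constants; the scatter is artificial.)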